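**Plan**

- Retrosynthesis: the quinone (ring B) goes back to a phenol with a free para position, masked as a benzyl ether. The C3–H and C4–H bonds go back to the C3=C4 double bond of an isoflav-3-ene.
- The pyran ring (ring C) is then cut at O1–C2 and at C4–C4a in one stroke, into 3,4-dimethoxyphenol and an α-aryl acrolein CH2=C(Ar)–CHO. The enal is cut at its =CH2 (formaldehyde) and at the aldehyde carbon (one-carbon homologation of a benzaldehyde).
- Enabling feature: O1 and C4 sit on the neighbouring ring A carbons C8a and C4a, and C4a is para to the C7 methoxy group. Ring A is therefore a phenol acting as a 1,3-C,O-bis-nucleophile, and C2–C3(aryl)–C4 is a 1,3-bis-electrophile at the enal level (C4 = carbonyl carbon, C2 = alkene terminus); an ortho-quinone methide links the two bond formations.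
- Forward: the ring B side chain is built first (steps 1–3), ring C is closed onto ring A as the two halves are joined (step 4), C3 is set (step 5), and ring B is unmasked and oxidised last (steps 6, 7).
- Stereochemistry: the only stereocentre, C3 (S), comes from face-selective hydrogenation of the C3=C4 bond with a chiral iridium N,P catalyst; the later steps are neutral or buffered and should leave it untouched.

Key step: step 4

Assumption: 2-hydroxy-3,4-dimethoxybenzaldehyde and 3,4-dimethoxyphenol are taken as purchasable, and in step 5 the ligand antipode that delivers the 3S product is the one used (both antipodes are available).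

**Step 1**
Reactants: 1 2-hydroxy-3,4-dimethoxybenzaldehyde
Product: 2 2-(benzyloxy)-3,4-dimethoxybenzaldehyde
Conditions: BnBr, K2CO3, DMF, 60 °C
Reagents that add atoms: benzyl bromide, BrCc1ccccc1
Why: Williamson etherification of the phenoxide should proceed cleanly, and the benzyl group masks the ring B phenol through the acidic and hydrogenation steps yet leaves under neutral hydrogenolysis.

**Step 2**
Reactants: 2 2-(benzyloxy)-3,4-dimethoxybenzaldehyde
Product: 4 [2-(benzyloxy)-3,4-dimethoxyphenyl]acetaldehyde, via enol ether 3 (not isolated)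
Conditions: Ph3P(CH2OMe)Cl, KOtBu, THF, 0 °C to rt; then 2 M aq. HCl, 50 °C
Reagents that add atoms: (methoxymethyl)triphenylphosphonium chloride, COC[P+](c1ccccc1)(c1ccccc1)c1ccccc1.[Cl-]; water, O
Why: Wittig methoxymethylenation followed by acid hydrolysis of the enol ether is the standard one-carbon homologation of an aryl aldehyde to an arylacetaldehyde, and the aryl ethers are stable to dilute acid.

**Step 3**
Reactants: 4 [2-(benzyloxy)-3,4-dimethoxyphenyl]acetaldehyde
Product: 5 2-[2-(benzyloxy)-3,4-dimethoxyphenyl]prop-2-enal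
Conditions: 37% aq. CH2O, pyrrolidine (10 mol %), EtCO2H (10 mol %), i-PrOH, 45 °C
Reagents that add atoms: formaldehyde, C=O
Why: Amine/acid-catalysed Mannich condensation with formaldehyde and β-elimination of the amine (α-methylenation of an aldehyde) should give the α-aryl acrolein, since the aldehyde has a single enolisable position.

**Step 4**
Reactants: 5 2-[2-(benzyloxy)-3,4-dimethoxyphenyl]prop-2-enal, 6 3,4-dimethoxyphenol
Product: 9 3-[2-(benzyloxy)-3,4-dimethoxyphenyl]-6,7-dimethoxy-2H-chromene, via benzodioxaborin 7 (not isolated), via ortho-quinone methide 8 (not isolated)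
Conditions: PhB(OH)2 (1.0 equiv), EtCO2H (0.3 equiv), toluene, reflux, Dean–Stark trap; concentration and chromatography without aqueous work-up
Reagents that add atoms: none
Why: Phenylboronic acid condenses with the phenol OH of 6 and the aldehyde of 5 so that the carbonyl carbon is handed to the ortho carbon C6 of the phenol through a six-membered boron-bridged transition state (C4–C4a bond), giving benzodioxaborin 7; on heating, 7 expels PhBO in a retro-[4+2] to the vinyl ortho-quinone methide 8, whose 1-oxatriene (O=C8a–C4a=C4–C3=C2) closes the O1–C2 bond with rearomatisation of ring A. The closest known reaction type is the boronic acid-mediated chromenylation of phenols with α,β-unsaturated aldehydes, the standard entry to 2H-chromenes from electron-rich phenols. The pyran ring (ring C) is closed by a thermal disrotatory oxa-6π electrocyclisation, a pericyclic closure that is formally 6-endo at the CH2 terminus, and no other ring is formed. No stereocentre is created in the product: C4 of 7 is racemic and is lost again, and the step delivers C3 as a prochiral alkene carbon for step 5. The step needs ortho-regioselectivity (C6 over C2 of 6), which should follow because C2 is flanked by OH and OMe while C6 is unhindered and para to the 3-methoxy group, and it needs 1,2- over 1,4-attack on the enal, which the boron tether should secure because it can reach only the carbonyl carbon, helped by the ortho-benzyloxy group that twists the aryl ring and slows self-dimerisation of the enal.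

**Step 5**
Reactants: 9 3-[2-(benzyloxy)-3,4-dimethoxyphenyl]-6,7-dimethoxy-2H-chromene
Product: 10 (3S)-3-[2-(benzyloxy)-3,4-dimethoxyphenyl]-6,7-dimethoxy-3,4-dihydro-2H-chromene
Conditions: [Ir(cod)(L)]BArF (1 mol %; cod = 1,5-cyclooctadiene, L = 4-tert-butyl-2-[2-(diphenylphosphino)phenyl]-4,5-dihydrooxazole as a single enantiomer, BArF = tetrakis[3,5-bis(trifluoromethyl)phenyl]borate), H2 (50 bar), CH2Cl2, rt
Reagents that add atoms: none
Why: Cationic iridium complexes of chiral phosphine–oxazoline ligands hydrogenate trisubstituted aryl alkenes, 3-aryl-2H-chromenes included, without a coordinating group (asymmetric hydrogenation), so the ligand should differentiate the two faces of C3=C4 and set C3 as S while the benzyl ether stays intact.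

**Step 6**
Reactants: 10 (3S)-3-[2-(benzyloxy)-3,4-dimethoxyphenyl]-6,7-dimethoxy-3,4-dihydro-2H-chromene
Product: 11 6-[(3S)-6,7-dimethoxy-3,4-dihydro-2H-chromen-3-yl]-2,3-dimethoxyphenol
Conditions: H2 (1 atm), Pd/C (10% Pd on carbon), EtOAc/MeOH, rt
Reagents that add atoms: none
Why: Hydrogenolysis of the benzyl aryl ether under neutral conditions should free the ring B phenol without touching the chroman C–O bonds (neither is a benzylic C–O bond) or the C3 centre.

**Step 7**
Reactants: 11 6-[(3S)-6,7-dimethoxy-3,4-dihydro-2H-chromen-3-yl]-2,3-dimethoxyphenol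
Product: 12 5-[(3S)-6,7-dimethoxy-3,4-dihydro-2H-chromen-3-yl]-2,3-dimethoxycyclohexa-2,5-diene-1,4-dione
Conditions: (KSO3)2NO (Fremy's salt, 2.5 equiv), aq. KH2PO4 buffer, acetone/H2O, rt
Reagents that add atoms: Fremy's salt (dipotassium nitrosodisulfonate), [K+].[K+].[O]N(S(=O)(=O)[O-])S(=O)(=O)[O-]
Why: In the Teuber oxidation one nitroxyl radical abstracts the phenolic hydrogen and a second couples through oxygen at the free para carbon and collapses to the para-quinone, so only ring B (the ring with a free OH) should react while the fully etherified ring A is inert, and the near-neutral buffer avoids base-induced quinone methide tautomerism at C3.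

**Compound list**

1 | 2-hydroxy-3,4-dimethoxybenzaldehyde | COc1ccc(C=O)c(O)c1OC | starting material
2 | 2-(benzyloxy)-3,4-dimethoxybenzaldehyde | COc1ccc(C=O)c(OCc2ccccc2)c1OC | intermediate
3 | 2-(benzyloxy)-3,4-dimethoxy-1-(2-methoxyethenyl)benzene (E/Z mixture) | COC=Cc1ccc(OC)c(OC)c1OCc1ccccc1 | intermediate
4 | [2-(benzyloxy)-3,4-dimethoxyphenyl]acetaldehyde | O=CCc1ccc(OC)c(OC)c1OCc1ccccc1 | intermediate
5 | 2-[2-(benzyloxy)-3,4-dimethoxyphenyl]prop-2-enal | O=CC(=C)c1ccc(OC)c(OC)c1OCc1ccccc1 | intermediate
6 | 3,4-dimethoxyphenol | COc1ccc(O)cc1OC | starting material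
7 | 4-{1-[2-(benzyloxy)-3,4-dimethoxyphenyl]ethenyl}-6,7-dimethoxy-2-phenyl-4H-1,3,2-benzodioxaborinine (racemic at C4) | COc1cc2OB(c3ccccc3)OC(C(=C)c3ccc(OC)c(OC)c3OCc3ccccc3)c2cc1OC | intermediate
8 | (6Z)-6-{2-[2-(benzyloxy)-3,4-dimethoxyphenyl]prop-2-en-1-ylidene}-3,4-dimethoxycyclohexa-2,4-dien-1-one | O=C1C=C(OC)C(OC)=C/C1=C/C(=C)c1ccc(OC)c(OC)c1OCc1ccccc1 | intermediate
9 | 3-[2-(benzyloxy)-3,4-dimethoxyphenyl]-6,7-dimethoxy-2H-chromene | COc1cc2OCC(=Cc2cc1OC)c1ccc(OC)c(OC)c1OCc1ccccc1 | intermediate
10 | (3S)-3-[2-(benzyloxy)-3,4-dimethoxyphenyl]-6,7-dimethoxy-3,4-dihydro-2H-chromene | COc1ccc([C@H]2COc3cc(OC)c(OC)cc3C2)c(OCc2ccccc2)c1OC | intermediate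
11 | 6-[(3S)-6,7-dimethoxy-3,4-dihydro-2H-chromen-3-yl]-2,3-dimethoxyphenol | COc1ccc([C@H]2COc3cc(OC)c(OC)cc3C2)c(O)c1OC | intermediate
12 | 5-[(3S)-6,7-dimethoxy-3,4-dihydro-2H-chromen-3-yl]-2,3-dimethoxycyclohexa-2,5-diene-1,4-dione | COC1=C(OC)C(=O)C([C@H]2COc3cc(OC)c(OC)cc3C2)=CC1=O | target

**Step count**

Total steps: 7. Longest linear sequence: 7 steps (1 to 12); phenol 6 enters as a purchased partner in step 4.

**Steps most likely to fail**

Step 4. Conjugate addition of the phenol to the unhindered β-carbon of the enal, or thermal self-dimerisation of the enal, may outrun the boron-templated ortho-hydroxyalkylation; the quinone methide may also be trapped by a second phenol before it cyclises. The fallback builds the same chromene through a coumarin. It sets out from 6 and 4 and comes back at 9. Phenol 6 is ortho-formylated (MgCl2, Et3N, paraformaldehyde, MeCN, reflux) at its unhindered ortho carbon to 2-hydroxy-4,5-dimethoxybenzaldehyde F1. Aldehyde 4 is oxidised (NaClO2, NaH2PO4, 2-methyl-2-butene, t-BuOH/H2O; Pinnick oxidation) to [2-(benzyloxy)-3,4-dimethoxyphenyl]acetic acid F2. Perkin condensation of the two (Ac2O, Et3N, 110 °C) should give 3-[2-(benzyloxy)-3,4-dimethoxyphenyl]-6,7-dimethoxy-2H-chromen-2-one F3. Reduction of the lactone with excess i-Bu2AlH (CH2Cl2, −78 to 0 °C) should give 2-{(1Z)-2-[2-(benzyloxy)-3,4-dimethoxyphenyl]-3-hydroxyprop-1-en-1-yl}-4,5-dimethoxyphenol F4, and Mitsunobu cyclisation (PPh3, diisopropyl azodicarboxylate, THF) closes the O1–C2 bond to give 9.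

Step 5. The ortho-benzyloxy group twists the 3-aryl ring and crowds the metal, so face selectivity may be poor or turnover slow. The fallback replaces asymmetric catalysis by resolution. It sets out from 9 and comes back at 11. Hydrogenation over Pd/C (H2, EtOAc/MeOH, rt) reduces the C3=C4 bond and cleaves the benzyl ether in one operation to racemic 6-(6,7-dimethoxy-3,4-dihydro-2H-chromen-3-yl)-2,3-dimethoxyphenol F5. Preparative chromatography on a polysaccharide chiral stationary phase should separate the enantiomers; the (3S)-enantiomer is 11, and 6-[(3R)-6,7-dimethoxy-3,4-dihydro-2H-chromen-3-yl]-2,3-dimethoxyphenol F6 is set aside.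

Step 7. Oxidation may go partly at the ortho position with loss of the neighbouring methoxy group, conversion of the poorly water-soluble phenol may stall, and any excursion to basic pH may racemise C3 through quinone methide tautomerism. The fallback introduces the para oxygen by a two-electron path and oxidises a hydroquinone instead. It sets out from 11 and comes back at 12. Elbs persulfate oxidation (K2S2O8, aq. NaOH, pyridine, 0 °C to rt) should give potassium 5-[(3S)-6,7-dimethoxy-3,4-dihydro-2H-chromen-3-yl]-4-hydroxy-2,3-dimethoxyphenyl sulfate F7. Acid hydrolysis (aq. HCl, 60 °C) gives 2-[(3S)-6,7-dimethoxy-3,4-dihydro-2H-chromen-3-yl]-5,6-dimethoxybenzene-1,4-diol F8, which Ag2O (Et2O, rt) should oxidise to 12.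

**Further compounds**

F1 | step 4 | 2-hydroxy-4,5-dimethoxybenzaldehyde | O=Cc1cc(OC)c(OC)cc1O
F2 | step 4 | [2-(benzyloxy)-3,4-dimethoxyphenyl]acetic acid | OC(=O)Cc1ccc(OC)c(OC)c1OCc1ccccc1
F3 | step 4 | 3-[2-(benzyloxy)-3,4-dimethoxyphenyl]-6,7-dimethoxy-2H-chromen-2-one | COc1cc2OC(=O)C(=Cc2cc1OC)c1ccc(OC)c(OC)c1OCc1ccccc1
F4 | step 4 | 2-{(1Z)-2-[2-(benzyloxy)-3,4-dimethoxyphenyl]-3-hydroxyprop-1-en-1-yl}-4,5-dimethoxyphenol | COc1cc(O)c(/C=C(\CO)c2ccc(OC)c(OC)c2OCc2ccccc2)cc1OC
F5 | step 5 | racemic 6-(6,7-dimethoxy-3,4-dihydro-2H-chromen-3-yl)-2,3-dimethoxyphenol | COc1ccc(C2COc3cc(OC)c(OC)cc3C2)c(O)c1OC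
F6 | step 5 | 6-[(3R)-6,7-dimethoxy-3,4-dihydro-2H-chromen-3-yl]-2,3-dimethoxyphenol | COc1ccc([C@@H]2COc3cc(OC)c(OC)cc3C2)c(O)c1OC
F7 | step 7 | potassium 5-[(3S)-6,7-dimethoxy-3,4-dihydro-2H-chromen-3-yl]-4-hydroxy-2,3-dimethoxyphenyl sulfate | COc1c(OC)c(O)c([C@H]2COc3cc(OC)c(OC)cc3C2)cc1OS(=O)(=O)[O-].[K+]
F8 | step 7 | 2-[(3S)-6,7-dimethoxy-3,4-dihydro-2H-chromen-3-yl]-5,6-dimethoxybenzene-1,4-diol | COc1c(OC)c(O)c([C@H]2COc3cc(OC)c(OC)cc3C2)cc1O
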